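## Analysis of the target

Eduesmine is a 7,7'-epoxylignan. It has one oxolane ring (O1, C2–C5) with 4-hydroxy-3-methoxyphenyl groups on C2 and C5 and hydroxymethyl groups on C3 and C4. All four ring carbons are stereocentres and all are S. Read from the SMILES, aryl and hydroxymethyl are cis on C2/C3 and on C5/C4, and the two hydroxymethyl groups are trans on C3/C4. The two aryl groups are therefore trans, and a twofold axis runs through O1 and the midpoint of C3–C4.

The sensitive sites are the benzylic ether carbons C2 and C5. Each is para to a free phenol, so acid or hot base can open the C–O bond through a quinone methide and let the centre relax to the more stable aryl-trans arrangement. The phenols are also easily oxidised. The difficulty is thus the relative configuration (two contra-thermodynamic cis contacts on either side of a trans junction) in a single enantiomer.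

The plan rests on the C3–C4 bond. It joins two identical halves, each made of an aryl ring, C2 (or C5), C3 (or C4) and its hydroxymethyl carbon. Each half is the carbon skeleton of ferulic acid, with the hydroxymethyl carbon as the former carboxyl carbon and C3/C4 as the carbon alpha to it.

## Retrosynthetic reasoning

**Unmasking (14 from 13 from 12).** The last two operations only remove protecting groups: two aryl methanesulfonates (13 to 14) and two primary silyl ethers (12 to 13). Both masks are chosen for what they do earlier. The sulfonates turn each para oxygen from a donor into an acceptor, so the benzylic carbons react by SN2 and not by ionisation. The silyl ethers stop the primary oxygens from competing for the benzylic electrophile. No skeletal bond changes here.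

**The ring oxygen (12 from 9).** Both ring C–O bonds of 12 (O1–C2 and O1–C5) are cut and the oxygen is removed altogether. This leads to the seven-membered cyclic sulfate 9, in which the two benzylic carbons still carry their original oxygens. The cut is made here because 9 has the wrong configuration at both benzylic carbons. An external oxygen nucleophile that enters at one carbon with inversion and then closes onto the other with inversion corrects both. The tether matters: the two carbinols of diol 7 are homotopic, so a reagent that must react at only one of them would give statistical mixtures. On a 1,4-diol it would also risk cyclodehydration to the wrong diastereomer. In 9 the first substitution is necessarily single, because the second leaving group becomes an anionic sulfate monoester. The forward reaction must achieve SN2 at a hindered secondary benzylic carbon without ionisation or elimination.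

**Back to the lactone oxidation level (9 from 8 from 7 from 6 from 5).** The sulfate comes from sulfite 8, the sulfite from diol 7, and 7 from tetraol 6 by silylation of the primary hydroxyls. The four C–O single bonds of 6 come from the two lactones of 5 by hydride reduction. Each lactone carbonyl becomes a hydroxymethyl group, and each lactone alkyl oxygen becomes a benzylic hydroxyl with its configuration untouched. This fixes the stereochemical bookkeeping:
- The cis ring fusion of 5 becomes, after rotation about the central bond, the trans relation of the two CH2O groups on C3/C4.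
- Each aryl group of 5 is trans to the carbonyl carbon on the adjacent ring-fusion carbon, which is why both benzylic centres must later be inverted.

**Enantiomer and phenol masking (5 from 4 from 3).** Compound 5 is one enantiomer of racemic 4, obtained by resolution. Compound 4 is the bis-methanesulfonate of the racemic bis-lactone 3. Mesylation precedes resolution because 4 is neutral, soluble and base-stable, and its sulfur atoms allow the absolute configuration to be assigned crystallographically. Half of the material is lost here, but that half has cost only two steps.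

**The skeleton (3 from 2 from 1).** In 3 the bond between the two ring-fusion carbons (the future C3–C4) and the two lactone C–O bonds are cut. This gives the bis(quinone methide) diacid 2, and then two molecules of ferulic acid 1. The central bond joins two carbons of like polarity, each alpha to a carboxyl group, so it is made by combining two radicals and not by a polar step. One operation on a commodity acid gives the whole carbon skeleton, both rings of 3 and all four stereocentres in a defined relative configuration. The forward reaction must achieve tail-to-tail coupling and double lactonisation without over-oxidation.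

## Alternatives that were turned down

**Alternative 1:** The two aryl–carbon bonds at C2 and C5 are disconnected.
- **Forward key step.** The twofold-symmetric bis-carbamate A1 is lithiated at both O–CH2 groups with s-BuLi and sparteine, used as whichever antipode delivers A3. Each carbanion is trapped by the aryl pinacol boronate A2, and a 1,2-shift of aryl from boron to carbon with loss of carbamate gives the bis-boronate A3.
- **For it.** The diamine sets the absolute configuration of both benzylic carbons, so no resolution is needed. On this point it is stronger than the chosen route. The aryl groups also arrive late, which suits analogues.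
- **Against it.** A3 is not the ring. Both C–B bonds must still be oxidised, and the resulting diol needs the same double-inversion closure, so the endgame is no shorter. A1 is a chiral tetra-oxygenated chain that needs its own multistep enantioselective preparation. Two lithiation–borylation events must succeed on one molecule, at beta-branched primary carbamates that lithiate slowly. The second event meets either a dianion or an existing boronate. The benzylic CH2 groups of the benzyl ethers are competing sites for s-BuLi.
- **Comparison.** The chosen route gives up reagent-controlled chirality. In exchange it makes the C3–C4 bond, both lactone rings and four stereocentres in one step from 1.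

**Alternative 2:** O1–C2 and the bond from C3 to its one-carbon substituent are disconnected, and that carbon comes from CO.
- **Forward key step.** The alkynol A4 is treated with PdI2 and KI under CO and air in methanol. The hydroxyl adds 5-endo-dig to the aryl-bearing alkyne carbon, and the vinylpalladium inserts CO and is trapped by methanol. The product is the dihydrofuran ester A5.
- **For it.** One catalytic step forms the ring and adds the missing carbon, and no symmetric diol has to be desymmetrised. On catalysis and on avoiding a resolution it is stronger than the chosen route.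
- **Against it.** It ignores the twofold symmetry, so the two halves are built by unrelated chemistry. A4 must first be made enantio- and diastereoselectively. The main problem comes after the key step. The tetrasubstituted C2=C3 alkene of A5 must take up hydrogen on the face that already carries the C4 and C5 substituents. Only this gives aryl cis to C3 and C3 trans to C4. It is the hindered face, so a hydroxyl-directed hydrogenation would be needed (for example with [Ir(cod)(PCy3)(py)]PF6) on a push–pull tetrasubstituted alkene. Benzyl ethers and benzylic ring C–O bonds would be at risk of hydrogenolysis. Ester reduction and deprotection then follow.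
- **Comparison.** In the chosen route the C3/C4 relation follows automatically from the ring fusion, and both cis contacts come from stereospecific SN2 steps.

**Alternative 3:** Both ring C–O bonds are disconnected and the ring oxygen comes from outside.
- **Forward key step.** The diol A6 is converted into its seven-membered cyclic sulfate A7. Tetrabutylammonium acetate opens A7 at one benzylic carbon with inversion. After methanolysis of the acetate, the alkoxide displaces the sulfate at the other benzylic carbon with inversion, giving the oxolane A8.
- **For it.** This is the cleanest way to turn a like-configured 1,4-diol into the cis,trans,cis ring. Because it is tethered, it avoids mono-activation of a symmetric diol. On this point it is as strong as anything available, and the chosen route uses the same closure in its own endgame (steps 6 to 8).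
- **Against it as a strategy.** It puts the strategic step on the heteroatom and leaves the hard part open: the C3–C4 bond and the four contiguous stereocentres of A6 would need a separate, longer asymmetric construction. The benzyl ethers of A8 also call for a final hydrogenolysis next to two benzylic ring C–O bonds.
- **Comparison.** The chosen strategy supplies the diol in five steps from 1 and uses fluoride-labile silyl ethers instead.

Key step: step 1

Remark on the chemistry: compounds 2, 3 and 4 are racemic and are written with the SMILES of the enantiomer that step 3 selects; the absolute configuration of 5 is to be confirmed by anomalous-dispersion crystallography before it is carried on.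

## Route

Step 1
Reactants: 1 (E)-ferulic acid (two molecules)
Product: 3 racemic cis-fused exo,exo bis-lactone 2,6-bis(4-hydroxy-3-methoxyphenyl)-3,7-dioxabicyclo[3.3.0]octane-4,8-dione, via bis(quinone methide) diacid 2 (not isolated)
Conditions: graphite-felt anode, Pt cathode, divided cell, constant potential at the first oxidation wave of 1, ca. 1 F/mol, aq. AcOH/NaOAc buffer (pH ca. 4)–acetone, 5 °C
Reagents that add atoms: none
Why: Anodic one-electron oxidation of the phenol of 1 with loss of a proton gives a phenoxyl radical whose spin is delocalised onto the side-chain carbon alpha to the carboxyl group; two such radicals combine there to form the central C–C bond of 2, and each carboxyl group then adds to the exocyclic methide carbon of the opposite half, which restores both arenes. The closest known reaction type is the oxidative tail-to-tail dehydrodimerisation of 4-hydroxycinnamic acids by FeCl3 or peroxidase/H2O2. Both gamma-lactone rings close in the 5-exo-trig mode, as 1,6-additions of oxygen to a quinone methide. The two ring-fusion centres arise in the radical coupling without facial control, but only the like (twofold-symmetric) diastereomer of 2 can close twice, and a bicyclo[3.3.0] skeleton can only be cis-fused. The two benzylic centres are set in the lactonisations: each aryl group takes the convex (exo) face, anti to the neighbouring ring, and the reversibility of carboxyl addition to a quinone methide should let this thermodynamic arrangement prevail. The step needs tail-to-tail regioselectivity over coupling through ring carbon 5 or the phenol oxygen, which the substrate supports only through its high spin density at the alpha carbon, and it needs the product to escape further oxidation, which is helped by holding the potential at the first wave of 1 (3 has lost the cinnamoyl conjugation) and by the low solubility of neutral 3. Unreacted 1 and acidic by-products are removed by a brief NaHCO3 wash.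

Step 2
Reactants: 3 racemic bis-lactone
Product: 4 racemic 2,6-bis(3-methoxy-4-methylsulfonyloxyphenyl)-3,7-dioxabicyclo[3.3.0]octane-4,8-dione
Conditions: MsCl, pyridine, CH2Cl2, 0 °C → rt
Reagents that add atoms: methanesulfonyl chloride, CS(=O)(=O)Cl
Why: O-Sulfonylation of the two phenols; pyridine is too weak a base to form the phenoxide (which would expel the lactone carboxylate para to it) or to enolise the lactones, so the four stereocentres are untouched. From here on each para oxygen is an acceptor, which closes the quinone methide channel for the rest of the route.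

Step 3
Reactants: 4 racemic bis-lactone bis-methanesulfonate
Product: 5 (1R,2R,5R,6R)-2,6-bis(3-methoxy-4-methylsulfonyloxyphenyl)-3,7-dioxabicyclo[3.3.0]octane-4,8-dione
Conditions: preparative SFC, amylose tris(3,5-dimethylphenylcarbamate) on silica, CO2/MeOH, 35 °C
Reagents that add atoms: none
Why: Resolution of enantiomers by chromatography on a chiral stationary phase, a physical separation that creates no stereocentre; the rigid twofold-symmetric bicycle with two lactone carbonyls and two aryl sulfonates offers the hydrogen-bond-acceptor and pi contacts on which carbamate-coated polysaccharide phases discriminate. The wanted antipode is identified crystallographically and the other is set aside.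

Step 4
Reactants: 5 (1R,2R,5R,6R)-bis-lactone bis-methanesulfonate
Product: 6 (1R,2S,3S,4R)-2,3-bis(hydroxymethyl)-1,4-bis(3-methoxy-4-methylsulfonyloxyphenyl)butane-1,4-diol
Conditions: LiBH4, THF, 0 °C → rt; aq. NH4Cl
Reagents that add atoms: none
Why: Borohydride reduction of both lactones to diols cleaves only acyl–oxygen bonds, so the benzylic C–O bonds and all four stereocentres are retained; LiBH4 is chosen over LiAlH4 because it leaves aryl sulfonates alone.

Step 5
Reactants: 6 tetraol
Product: 7 (1R,2S,3S,4R)-2,3-bis(tert-butyldimethylsilyloxymethyl)-1,4-bis(3-methoxy-4-methylsulfonyloxyphenyl)butane-1,4-diol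
Conditions: TBSCl (2.1 equiv), imidazole, DMF, 0 °C
Reagents that add atoms: tert-butyldimethylsilyl chloride, CC(C)(C)[Si](C)(C)Cl
Why: Sterically controlled silylation: the primary hydroxyls react far faster than the secondary benzylic ones, each flanked by an aryl group and a branched carbon. The silyl ethers keep the primary oxygens from acting as nucleophiles toward the benzylic electrophile in step 8.

Step 6
Reactants: 7 bis-silyl diol
Product: 8 (4R,5S,6S,7R)-5,6-bis(tert-butyldimethylsilyloxymethyl)-4,7-bis(3-methoxy-4-methylsulfonyloxyphenyl)-1,3,2-dioxathiepane 2-oxide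
Conditions: SOCl2, Et3N, CH2Cl2, 0 °C
Reagents that add atoms: thionyl chloride, O=S(Cl)Cl
Why: Cyclic sulfite formation from a 1,4-diol through the chlorosulfite; only O–S bonds form, so configuration is retained, and because the two oxygens are related by the twofold axis a single sulfite results.

Step 7
Reactants: 8 cyclic sulfite
Product: 9 (4R,5S,6S,7R)-5,6-bis(tert-butyldimethylsilyloxymethyl)-4,7-bis(3-methoxy-4-methylsulfonyloxyphenyl)-1,3,2-dioxathiepane 2,2-dioxide
Conditions: RuCl3 (cat.), NaIO4, MeCN/CH2Cl2/H2O, 0 °C
Reagents that add atoms: sodium periodate, [Na+].[O-]I(=O)(=O)=O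
Why: RuO4-catalysed oxidation of the sulfite sulfur to the sulfate, the standard second stage of cyclic sulfate synthesis; brief exposure at 0 °C and the sulfonate-deactivated arenes should confine oxidation to sulfur. The benzylic cyclic sulfate is used at once.

Step 8
Reactants: 9 cyclic sulfate
Product: 12 (2S,3S,4S,5S)-3,4-bis(tert-butyldimethylsilyloxymethyl)-2,5-bis(3-methoxy-4-methylsulfonyloxyphenyl)oxolane, via acetoxy sulfate salt 10 (not isolated), via hydroxy sulfate salt 11 (not isolated)
Conditions: Bu4NOAc, THF, 0 °C → rt; then K2CO3, MeOH, rt → 40 °C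
Reagents that add atoms: tetrabutylammonium acetate, CC(=O)[O-].CCCC[N+](CCCC)(CCCC)CCCC
Why: Nucleophilic opening of a cyclic sulfate: acetate attacks one of the two equivalent benzylic carbons by SN2 with inversion, and the sulfate monoester anion of 10 is inert to a second intermolecular attack. Methanolysis of the acetate frees the alkoxide of 11, which displaces the sulfate in a 5-exo-tet SN2 closure with inversion at the second benzylic carbon, so both aryl-bearing centres end up inverted relative to 7 (aryl cis to the neighbouring CH2O group) while C3 and C4 are untouched and the acetate oxygen becomes O1. The electron-poor sulfonyloxyarenes disfavour ionisation, and the silylated primary oxygens cannot compete.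

Step 9
Reactants: 12 bis-silyl oxolane
Product: 13 (2S,3S,4S,5S)-3,4-bis(hydroxymethyl)-2,5-bis(3-methoxy-4-methylsulfonyloxyphenyl)oxolane
Conditions: TBAF, AcOH, THF, rt
Reagents that add atoms: none
Why: Fluoride-induced cleavage of the two primary silyl ethers; acetic acid buffers the basicity of the fluoride so that the aryl sulfonates and the ring stay intact.

Step 10
Reactants: 13 diol bis-methanesulfonate
Product: 14 eduesmine, (2S,3S,4S,5S)-2,5-bis(4-hydroxy-3-methoxyphenyl)-3,4-bis(hydroxymethyl)oxolane
Conditions: KOH, MeOH/H2O, 60 °C, Ar; aq. NH4Cl
Reagents that add atoms: none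
Why: Alkaline hydrolysis of the aryl methanesulfonates (attack at sulfur, phenoxide as leaving group); the ring is never exposed to acid, since the free para-hydroxybenzyl ether carbons would epimerise through quinone methide cations, and the work-up is held near neutral.

## Compound list

1 | (E)-ferulic acid, (2E)-3-(4-hydroxy-3-methoxyphenyl)prop-2-enoic acid | COc1cc(/C=C/C(=O)O)ccc1O | starting material
2 | like (twofold-symmetric) diastereomer of 2,3-bis[(3-methoxy-4-oxocyclohexa-2,5-dien-1-ylidene)methyl]butanedioic acid, racemic, methide alkene geometry not fixed, not isolated | COC1=CC(=C[C@H](C(=O)O)[C@@H](C(=O)O)C=C2C=CC(=O)C(OC)=C2)C=CC1=O | intermediate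
3 | racemic (1R*,2R*,5R*,6R*)-2,6-bis(4-hydroxy-3-methoxyphenyl)-3,7-dioxabicyclo[3.3.0]octane-4,8-dione, cis-fused, both aryl groups exo | COc1cc([C@@H]2OC(=O)[C@@H]3[C@H]2C(=O)O[C@H]3c4ccc(O)c(OC)c4)ccc1O | intermediate
4 | racemic (1R*,2R*,5R*,6R*)-2,6-bis(3-methoxy-4-methylsulfonyloxyphenyl)-3,7-dioxabicyclo[3.3.0]octane-4,8-dione | COc1cc([C@@H]2OC(=O)[C@@H]3[C@H]2C(=O)O[C@H]3c4ccc(OS(C)(=O)=O)c(OC)c4)ccc1OS(C)(=O)=O | intermediate
5 | (1R,2R,5R,6R)-2,6-bis(3-methoxy-4-methylsulfonyloxyphenyl)-3,7-dioxabicyclo[3.3.0]octane-4,8-dione | COc1cc([C@@H]2OC(=O)[C@@H]3[C@H]2C(=O)O[C@H]3c4ccc(OS(C)(=O)=O)c(OC)c4)ccc1OS(C)(=O)=O | intermediate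
6 | (1R,2S,3S,4R)-2,3-bis(hydroxymethyl)-1,4-bis(3-methoxy-4-methylsulfonyloxyphenyl)butane-1,4-diol | COc1cc([C@H](O)[C@H](CO)[C@@H](CO)[C@@H](O)c2ccc(OS(C)(=O)=O)c(OC)c2)ccc1OS(C)(=O)=O | intermediate
7 | (1R,2S,3S,4R)-2,3-bis(tert-butyldimethylsilyloxymethyl)-1,4-bis(3-methoxy-4-methylsulfonyloxyphenyl)butane-1,4-diol | COc1cc([C@H](O)[C@H](CO[Si](C)(C)C(C)(C)C)[C@@H](CO[Si](C)(C)C(C)(C)C)[C@@H](O)c2ccc(OS(C)(=O)=O)c(OC)c2)ccc1OS(C)(=O)=O | intermediate
8 | (4R,5S,6S,7R)-5,6-bis(tert-butyldimethylsilyloxymethyl)-4,7-bis(3-methoxy-4-methylsulfonyloxyphenyl)-1,3,2-dioxathiepane 2-oxide | COc1cc([C@@H]2OS(=O)O[C@@H](c3ccc(OS(C)(=O)=O)c(OC)c3)[C@H](CO[Si](C)(C)C(C)(C)C)[C@H]2CO[Si](C)(C)C(C)(C)C)ccc1OS(C)(=O)=O | intermediate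
9 | (4R,5S,6S,7R)-5,6-bis(tert-butyldimethylsilyloxymethyl)-4,7-bis(3-methoxy-4-methylsulfonyloxyphenyl)-1,3,2-dioxathiepane 2,2-dioxide | COc1cc([C@@H]2OS(=O)(=O)O[C@@H](c3ccc(OS(C)(=O)=O)c(OC)c3)[C@H](CO[Si](C)(C)C(C)(C)C)[C@H]2CO[Si](C)(C)C(C)(C)C)ccc1OS(C)(=O)=O | intermediate
10 | tetrabutylammonium (1R,2S,3S,4S)-4-acetoxy-2,3-bis(tert-butyldimethylsilyloxymethyl)-1,4-bis(3-methoxy-4-methylsulfonyloxyphenyl)butyl sulfate, not isolated | COc1cc([C@@H](OC(C)=O)[C@H](CO[Si](C)(C)C(C)(C)C)[C@@H](CO[Si](C)(C)C(C)(C)C)[C@@H](OS(=O)(=O)[O-])c2ccc(OS(C)(=O)=O)c(OC)c2)ccc1OS(C)(=O)=O.CCCC[N+](CCCC)(CCCC)CCCC | intermediate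
11 | tetrabutylammonium (1R,2S,3S,4S)-4-hydroxy-2,3-bis(tert-butyldimethylsilyloxymethyl)-1,4-bis(3-methoxy-4-methylsulfonyloxyphenyl)butyl sulfate, not isolated | COc1cc([C@@H](O)[C@H](CO[Si](C)(C)C(C)(C)C)[C@@H](CO[Si](C)(C)C(C)(C)C)[C@@H](OS(=O)(=O)[O-])c2ccc(OS(C)(=O)=O)c(OC)c2)ccc1OS(C)(=O)=O.CCCC[N+](CCCC)(CCCC)CCCC | intermediate
12 | (2S,3S,4S,5S)-3,4-bis(tert-butyldimethylsilyloxymethyl)-2,5-bis(3-methoxy-4-methylsulfonyloxyphenyl)oxolane | COc1cc([C@H]2O[C@H](c3ccc(OS(C)(=O)=O)c(OC)c3)[C@H](CO[Si](C)(C)C(C)(C)C)[C@H]2CO[Si](C)(C)C(C)(C)C)ccc1OS(C)(=O)=O | intermediate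
13 | (2S,3S,4S,5S)-3,4-bis(hydroxymethyl)-2,5-bis(3-methoxy-4-methylsulfonyloxyphenyl)oxolane | COc1cc([C@H]2O[C@H](c3ccc(OS(C)(=O)=O)c(OC)c3)[C@H](CO)[C@H]2CO)ccc1OS(C)(=O)=O | intermediate
14 | eduesmine, (2S,3S,4S,5S)-2,5-bis(4-hydroxy-3-methoxyphenyl)-3,4-bis(hydroxymethyl)oxolane | COc1cc([C@H]2O[C@H](c3ccc(O)c(OC)c3)[C@H](CO)[C@H]2CO)ccc1O | target

## Step count and least certain steps

Total step count: 10. Longest linear sequence: 10 steps (the route is linear from 1).

**Step 1 (key step).**
- **What may go wrong.** Unselective radical coupling through ring carbon 5 or the phenol oxygen instead of tail to tail. Coupling to the unlike diastereomer, which cannot lactonise twice. Further oxidation of the product, or fouling of the anode by a polymer film. Nothing in 1 blocks the other spin-bearing positions, and the product still carries oxidisable phenols.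
- **Fallback.** The electrode is replaced by a dissolved one-electron oxidant. Compound 1 is treated with FeCl3 in aqueous acetone at room temperature. The oxidant has a fixed potential that should not reach the product, there is no surface to foul, and the neutral bis-lactone can crystallise out. This sets out from 1 and returns at 3 with no new compound.

**Step 8.**
- **What may go wrong.** Partial ionisation of the benzylic sulfate, with loss of stereochemical fidelity. E2 elimination toward a styrene. Slow displacement of the anionic sulfate leaving group, which would give time for methanolysis of an aryl sulfonate or for silyl migration to the new alkoxide. Lability of the benzylic cyclic sulfate from step 7 belongs to the same risk.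
- **Fallback.** A stepwise sequence sets out from 7 and bypasses 8 and 9.
  - Mitsunobu esterification of 7 with one equivalent of 4-nitrobenzoic acid (PPh3, DIAD, toluene, −20 °C) inverts one carbinol. It gives (1S,2S,3S,4R)-2,3-bis(tert-butyldimethylsilyloxymethyl)-4-hydroxy-1,4-bis(3-methoxy-4-methylsulfonyloxyphenyl)butyl 4-nitrobenzoate F1.
  - Mesylation (MsCl, Et3N, CH2Cl2, −20 °C) gives the 4-methylsulfonyloxy analogue, (1S,2S,3S,4R)-2,3-bis(tert-butyldimethylsilyloxymethyl)-4-methylsulfonyloxy-1,4-bis(3-methoxy-4-methylsulfonyloxyphenyl)butyl 4-nitrobenzoate F2.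
  - K2CO3 in MeOH at 0 °C removes the nitrobenzoate, and the alkoxide closes onto the mesylate with inversion, returning to the route at 12.
  - The price is that mono-esterification of a symmetric diol is statistical. Recovered 7 is recycled, and any oxolane formed by direct cyclodehydration must be separated.

**Step 3.**
- **What may go wrong.** Insufficient separation or low loading on the chiral phase, for instance because 4 is poorly soluble in the mobile phase. The step would then not supply enough 5.
- **Fallback.** A covalent resolution sets out from racemic 4.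
  - Racemic 4 is taken through steps 4 and 5 unresolved. This gives 6 together with its mirror image, (1S,2R,3R,4S)-2,3-bis(hydroxymethyl)-1,4-bis(3-methoxy-4-methylsulfonyloxyphenyl)butane-1,4-diol F3. It then gives 7 together with its mirror image, (1S,2R,3R,4S)-2,3-bis(tert-butyldimethylsilyloxymethyl)-1,4-bis(3-methoxy-4-methylsulfonyloxyphenyl)butane-1,4-diol F4.
  - Acylation with (1S)-camphanoyl chloride (pyridine, DMAP, CH2Cl2) gives two diastereomers: the bis[(1S,4R)-camphanate] of 7 F5 and the bis[(1S,4R)-camphanate] of the mirror-image diol F6. They are separated by crystallisation or ordinary chromatography.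
  - K2CO3 in MeOH cleaves F5 and returns to the route at 7.

**Step 10.**
- **What may go wrong.** Opening of the ring at a phenoxide-bearing benzylic ether carbon in hot hydroxide (quinone methide formation, then re-closure with epimerisation), or incomplete S–O cleavage.
- **Fallback.** The sulfonates are removed without hydroxide and before desilylation, setting out from 12.
  - LiN(iPr)2 in THF (−78 → 0 °C) deprotonates the S-methyl groups. Loss of sulfene releases the phenoxides and gives (2S,3S,4S,5S)-3,4-bis(tert-butyldimethylsilyloxymethyl)-2,5-bis(4-hydroxy-3-methoxyphenyl)oxolane F7.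
  - TBAF buffered with AcOH in THF removes the silyl ethers and returns to the route at 14.

## Further compounds

F0 | step 1 | none | none
F1 | step 8 | (1S,2S,3S,4R)-2,3-bis(tert-butyldimethylsilyloxymethyl)-4-hydroxy-1,4-bis(3-methoxy-4-methylsulfonyloxyphenyl)butyl 4-nitrobenzoate | COc1cc([C@@H](OC(=O)c2ccc(cc2)[N+](=O)[O-])[C@H](CO[Si](C)(C)C(C)(C)C)[C@@H](CO[Si](C)(C)C(C)(C)C)[C@@H](O)c2ccc(OS(C)(=O)=O)c(OC)c2)ccc1OS(C)(=O)=O
F2 | step 8 | (1S,2S,3S,4R)-2,3-bis(tert-butyldimethylsilyloxymethyl)-4-methylsulfonyloxy-1,4-bis(3-methoxy-4-methylsulfonyloxyphenyl)butyl 4-nitrobenzoate | COc1cc([C@@H](OC(=O)c2ccc(cc2)[N+](=O)[O-])[C@H](CO[Si](C)(C)C(C)(C)C)[C@@H](CO[Si](C)(C)C(C)(C)C)[C@@H](OS(C)(=O)=O)c2ccc(OS(C)(=O)=O)c(OC)c2)ccc1OS(C)(=O)=O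
F3 | step 3 | (1S,2R,3R,4S)-2,3-bis(hydroxymethyl)-1,4-bis(3-methoxy-4-methylsulfonyloxyphenyl)butane-1,4-diol | COc1cc([C@@H](O)[C@@H](CO)[C@H](CO)[C@H](O)c2ccc(OS(C)(=O)=O)c(OC)c2)ccc1OS(C)(=O)=O
F4 | step 3 | (1S,2R,3R,4S)-2,3-bis(tert-butyldimethylsilyloxymethyl)-1,4-bis(3-methoxy-4-methylsulfonyloxyphenyl)butane-1,4-diol | COc1cc([C@@H](O)[C@@H](CO[Si](C)(C)C(C)(C)C)[C@H](CO[Si](C)(C)C(C)(C)C)[C@H](O)c2ccc(OS(C)(=O)=O)c(OC)c2)ccc1OS(C)(=O)=O
F5 | step 3 | bis[(1S,4R)-camphanate] of 7 | COc1cc([C@H](OC(=O)[C@@]34CC[C@@](C)(C(=O)O3)C4(C)C)[C@H](CO[Si](C)(C)C(C)(C)C)[C@@H](CO[Si](C)(C)C(C)(C)C)[C@@H](OC(=O)[C@@]34CC[C@@](C)(C(=O)O3)C4(C)C)c2ccc(OS(C)(=O)=O)c(OC)c2)ccc1OS(C)(=O)=O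
F6 | step 3 | bis[(1S,4R)-camphanate] of F4 | COc1cc([C@@H](OC(=O)[C@@]34CC[C@@](C)(C(=O)O3)C4(C)C)[C@@H](CO[Si](C)(C)C(C)(C)C)[C@H](CO[Si](C)(C)C(C)(C)C)[C@H](OC(=O)[C@@]34CC[C@@](C)(C(=O)O3)C4(C)C)c2ccc(OS(C)(=O)=O)c(OC)c2)ccc1OS(C)(=O)=O
F7 | step 10 | (2S,3S,4S,5S)-3,4-bis(tert-butyldimethylsilyloxymethyl)-2,5-bis(4-hydroxy-3-methoxyphenyl)oxolane | COc1cc([C@H]2O[C@H](c3ccc(O)c(OC)c3)[C@H](CO[Si](C)(C)C(C)(C)C)[C@H]2CO[Si](C)(C)C(C)(C)C)ccc1O
A1 | alternative 1 | (2S,3S)-2,3-bis(benzyloxymethyl)butane-1,4-diyl bis(N,N-diisopropylcarbamate) | CC(C)N(C(C)C)C(=O)OC[C@H](COCc1ccccc1)[C@@H](COCc1ccccc1)COC(=O)N(C(C)C)C(C)C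
A2 | alternative 1 | 2-(4-benzyloxy-3-methoxyphenyl)-4,4,5,5-tetramethyl-1,3,2-dioxaborolane | COc1cc(B2OC(C)(C)C(C)(C)O2)ccc1OCc1ccccc1
A3 | alternative 1 | twofold-symmetric 1,4-bis(4-benzyloxy-3-methoxyphenyl)-2,3-bis(benzyloxymethyl)butane-1,4-diyl bis(pinacol boronate) | COc1cc([C@H](B2OC(C)(C)C(C)(C)O2)[C@H](COCc2ccccc2)[C@@H](COCc2ccccc2)[C@@H](B2OC(C)(C)C(C)(C)O2)c2ccc(OCc3ccccc3)c(OC)c2)ccc1OCc1ccccc1
A4 | alternative 2 | (1S,2S)-1,4-bis(4-benzyloxy-3-methoxyphenyl)-2-(tert-butyldimethylsilyloxymethyl)but-3-yn-1-ol | COc1cc(C#C[C@@H](CO[Si](C)(C)C(C)(C)C)[C@H](O)c2ccc(OCc3ccccc3)c(OC)c2)ccc1OCc1ccccc1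
A5 | alternative 2 | methyl 4,5-cis-2,5-bis(4-benzyloxy-3-methoxyphenyl)-4-(tert-butyldimethylsilyloxymethyl)-4,5-dihydrofuran-3-carboxylate | COC(=O)C1=C(c2ccc(OCc3ccccc3)c(OC)c2)O[C@H](c2ccc(OCc3ccccc3)c(OC)c2)[C@@H]1CO[Si](C)(C)C(C)(C)C
A6 | alternative 3 | (1R,2S,3S,4R)-2,3-bis(benzyloxymethyl)-1,4-bis(3-methoxy-4-methylsulfonyloxyphenyl)butane-1,4-diol | COc1cc([C@H](O)[C@H](COCc2ccccc2)[C@@H](COCc2ccccc2)[C@@H](O)c2ccc(OS(C)(=O)=O)c(OC)c2)ccc1OS(C)(=O)=O
A7 | alternative 3 | (4R,5S,6S,7R)-5,6-bis(benzyloxymethyl)-4,7-bis(3-methoxy-4-methylsulfonyloxyphenyl)-1,3,2-dioxathiepane 2,2-dioxide | COc1cc([C@@H]2OS(=O)(=O)O[C@@H](c3ccc(OS(C)(=O)=O)c(OC)c3)[C@H](COCc3ccccc3)[C@H]2COCc2ccccc2)ccc1OS(C)(=O)=O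
A8 | alternative 3 | (2S,3S,4S,5S)-3,4-bis(benzyloxymethyl)-2,5-bis(3-methoxy-4-methylsulfonyloxyphenyl)oxolane | COc1cc([C@H]2O[C@H](c3ccc(OS(C)(=O)=O)c(OC)c3)[C@H](COCc3ccccc3)[C@H]2COCc2ccccc2)ccc1OS(C)(=O)=O
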